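**Retrosynthetic overview**
1. (6R)-ε,ψ-Carotene (δ-carotene) ⇒ Wittig at C11=C12: (R)-ε-C15 phosphonium salt + acyclic C25 aldehyde (apo-12′-lycopenal).
2. Apo-12′-lycopenal ⇒ Wittig at C11′=C12′: acyclic ψ-C15 phosphonium salt + C10-dialdehyde.
3. (R)-ε-C15 salt ⇒ the same ψ-C15 salt, by a catalytic enantioselective proton-initiated ψ→ε ring closure (H+ at C2, C1–C6 bond, loss of H-4), the sequence used by lycopene ε-cyclase.
4. ψ-C15 salt ⇒ (E,E)-pseudoionone + vinyl Grignard + Ph3P·HBr; one acyclic salt supplies both end groups.
5. Ring order: the single ring (ε-ring, carrying the only stereocentre C6) is closed once, on the C15 Wittig salt, before the polyene is assembled.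

Assumption: pseudoionone (1) is used as the geometrically pure (3E,5E) isomer (bought as such or fractionated from the technical mixture), because the 5Z isomer would give 5Z carotenoids and erode the ee of the ring closure.
Assumption: a single antipode of the chiral acid is used in step 4; which antipode gives 6R has to be fixed in a first run.
Carotenoid numbering is used in the text (ε half unprimed, ψ half primed).

Step 1
Reactants: 1 (3E,5E)-pseudoionone [(3E,5E)-6,10-dimethylundeca-3,5,9-trien-2-one]
Product: 2 vinyl-ψ-ionol [(4E,6E)-3,7,11-trimethyldodeca-1,4,6,10-tetraen-3-ol, racemic at C3]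
Conditions: CH2=CHMgBr (1.2 equiv), THF, −20 → 0 °C; sat. aq. NH4Cl
Reagents that add atoms: vinylmagnesium bromide, C=C[Mg]Br
Why: Grignard 1,2-addition to the dienone carbonyl (a hard vinyl nucleophile at low temperature gives no conjugate addition) forms the tertiary bis-allylic carbinol, whose racemic centre is erased in step 2.

Step 2
Reactants: 2 vinyl-ψ-ionol
Product: 3 ψ-C15 phosphonium bromide {[(2E,4E,6E)-3,7,11-trimethyldodeca-2,4,6,10-tetraen-1-yl]triphenylphosphonium bromide}
Conditions: Ph3P·HBr (1.0 equiv), MeOH, 0 °C → rt; crystallise to the 2E salt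
Reagents that add atoms: triphenylphosphine hydrobromide, [Br-].[PH+](c1ccccc1)(c1ccccc1)c1ccccc1
Why: SN1′ allylic transposition, in which Ph3PH+ ionises the tertiary allylic alcohol to a heptatrienyl cation that Ph3P captures at the unhindered primary terminus, giving the fully conjugated triene salt (the standard C15 Wittig-salt formation of carotenoid manufacture), E at the new trisubstituted bond after crystallisation.

Step 3
Reactants: 3 ψ-C15 phosphonium bromide (about half of the batch); 4 C10-dialdehyde [(2E,4E,6E)-2,7-dimethylocta-2,4,6-trienedial]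
Product: 6 12′-apo-ψ-caroten-12′-al (apo-12′-lycopenal), via ψ-C15 ylide 5 (not isolated)
Conditions: NaOMe (1.05 equiv), MeOH/CH2Cl2, 3 added slowly to 4 (2 equiv), 0 °C → rt; then n-heptane, reflux (Z→E); crystallise
Reagents that add atoms: none
Why: Wittig olefination of one formyl group of the symmetrical dialdehyde by the semi-stabilised allylic ylide, double olefination being held back by excess 4 and inverse addition, and the hindered Z isomer at the new C11′=C12′ bond reverting to E on heating.

Step 4
Reactants: 3 ψ-C15 phosphonium bromide (second half of the batch)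
Product: 9 (R)-ε-C15 phosphonium triflimide, via ψ-C15 phosphonium triflimide 7 (not isolated), via ring cation 8 (not isolated)
Conditions: AgNTf2 (1.0 equiv), CH2Cl2, 0 °C, filter off AgBr; then the appropriate enantiomer of IDPi (confined BINOL-derived imidodiphosphorimidate Brønsted acid, 5 mol %), (CF3)3COH/CH2Cl2, −40 °C, dark, Ar
Reagents that add atoms: silver bis(trifluoromethanesulfonyl)imide, [Ag+].[N-](S(=O)(=O)C(F)(F)F)S(=O)(=O)C(F)(F)F
Why: Proposed new method: after in-flask Br−→NTf2− exchange (HBr is a weaker and HNTf2 a stronger acid than the catalyst, so the chiral acid stays the only proton source), the confined acid protonates C2 of the only basic alkene (the isolated Me2C=CH; the triene is deactivated by the adjacent Ph3P+ just as the dienone is in pseudoionone), the C1 cation held in a chair fold inside the chiral anion is captured by C6 of the 5E alkene (6-endo, Markovnikov, avoiding vicinal quaternary carbons) to give cation 8 with C6 set as R by the catalyst-enforced fold, and the counter-anion removes H-4 to leave the ε (Δ4) ring; the closest known reaction types are the Brønsted-acid cyclisation of pseudoionone to α-ionone and IDPi-catalysed proton-initiated asymmetric polyene cyclisations in fluorinated alcohols.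

Step 5
Reactants: 9 (R)-ε-C15 phosphonium triflimide; 6 apo-12′-lycopenal
Product: 11 (6R)-ε,ψ-carotene (δ-carotene), via ε-C15 ylide 10 (not isolated)
Conditions: NaOMe (1.1 equiv), MeOH/CH2Cl2, 0 °C → rt; then n-heptane, reflux, dark (Z→E); crystallise (CH2Cl2/MeOH)
Reagents that add atoms: none
Why: Wittig olefination forming C11=C12, in which C6 is not acidified in ylide 10 and 6 has no stereocentre, so the R centre from step 4 is carried through unchanged and the hindered 11Z isomer is isomerised thermally to the all-E target.

**Compound list**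
1 | (3E,5E)-pseudoionone, (3E,5E)-6,10-dimethylundeca-3,5,9-trien-2-one | CC(=O)/C=C/C=C(C)/CCC=C(C)C | starting material
2 | vinyl-ψ-ionol, (4E,6E)-3,7,11-trimethyldodeca-1,4,6,10-tetraen-3-ol (racemic) | C=CC(C)(O)/C=C/C=C(C)/CCC=C(C)C | intermediate
3 | ψ-C15 phosphonium bromide, [(2E,4E,6E)-3,7,11-trimethyldodeca-2,4,6,10-tetraen-1-yl]triphenylphosphonium bromide | CC(C)=CCC/C(C)=C/C=C/C(C)=C/C[P+](c1ccccc1)(c1ccccc1)c1ccccc1.[Br-] | intermediate
4 | C10-dialdehyde, (2E,4E,6E)-2,7-dimethylocta-2,4,6-trienedial | O=C/C(C)=C/C=C/C=C(C)/C=O | starting material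
5 | ψ-C15 ylide, (2E,4E,6E)-3,7,11-trimethyldodeca-2,4,6,10-tetraen-1-ylidene(triphenyl)phosphorane (not isolated) | CC(C)=CCC/C(C)=C/C=C/C(C)=C/[CH-][P+](c1ccccc1)(c1ccccc1)c1ccccc1 | intermediate
6 | apo-12′-lycopenal, (2E,4E,6E,8E,10E,12E,14E)-2,7,11,15,19-pentamethylicosa-2,4,6,8,10,12,14,18-octaenal | CC(C)=CCC/C(C)=C/C=C/C(C)=C/C=C/C(C)=C/C=C/C=C(C)/C=O | intermediate
7 | ψ-C15 phosphonium triflimide, cation of 3 with bis(trifluoromethanesulfonyl)imide counter-ion (not isolated) | CC(C)=CCC/C(C)=C/C=C/C(C)=C/C[P+](c1ccccc1)(c1ccccc1)c1ccccc1.[N-](S(=O)(=O)C(F)(F)F)S(=O)(=O)C(F)(F)F | intermediate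
8 | ring cation, monocyclic tertiary C5 carbocation with C6 already R, ion-paired with the chiral IDPi anion and NTf2− (anions not drawn; not isolated) | c1ccccc1[P+](c1ccccc1)(c1ccccc1)C/C=C(C)/C=C/[C@H]1[C+](C)CCCC1(C)C | intermediate
9 | (R)-ε-C15 phosphonium triflimide, {(2E,4E)-3-methyl-5-[(1R)-2,6,6-trimethylcyclohex-2-en-1-yl]penta-2,4-dien-1-yl}triphenylphosphonium bis(trifluoromethanesulfonyl)imide | c1ccccc1[P+](c1ccccc1)(c1ccccc1)C/C=C(C)/C=C/[C@H]1C(C)=CCCC1(C)C.[N-](S(=O)(=O)C(F)(F)F)S(=O)(=O)C(F)(F)F | intermediate
10 | ε-C15 ylide, phosphorane from 9 (not isolated) | c1ccccc1[P+](c1ccccc1)(c1ccccc1)[CH-]/C=C(C)/C=C/[C@H]1C(C)=CCCC1(C)C | intermediate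
11 | (6R)-ε,ψ-carotene (δ-carotene, CNP0405345.1), all-E | CC(C)=CCC/C(C)=C/C=C/C(C)=C/C=C/C(C)=C/C=C/C=C(C)/C=C/C=C(C)/C=C/[C@H]1C(C)=CCCC1(C)C | target

**Totals**
Total step count: 5. Longest linear sequence: 4 steps (1 → 2 → 3 → 9 → 11, or 1 → 2 → 3 → 6 → 11).

**Steps most likely to fail, with fallbacks**

Step 4 is the riskiest. The substrate is cationic and the asymmetric closure is untested on it. Possible failures are low turnover, loss of H-6 or a methyl proton instead of H-4 (β- or γ-ring salts), low ee, and isomeric salts that are hard to separate. The fallback sets out from compound 1 and comes back to the route at compound 10. It moves the same proton-initiated ring closure to the neutral C13 ketone, where it is established, and sets the stereocentre by separation instead of catalyst control. Treating 1 with 85 % H3PO4 at 25–30 °C gives (±)-α-ionone F1. Preparative chromatography on a cellulose tris(3,5-dimethylphenylcarbamate) phase gives (R)-α-ionone F2, and the S enantiomer is set aside. Vinylmagnesium bromide in THF at −20 °C adds to F2 to give (R)-vinyl-α-ionol F3 as an inconsequential mixture of carbinol epimers. Ph3P·HBr in MeOH converts F3 into the (R)-ε-C15 phosphonium bromide F4. NaOMe deprotonates F4 to the same ylide 10, which is condensed with 6 as in the main route.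

Step 5 is the second risk. The long polyenal 6 is poorly soluble, the new bond forms as an E/Z mixture, and any ψ-, β- or γ-salt carried in 9 would give lycopene or isomeric carotenes that are hard to remove from the hydrocarbon product. The fallback sets out from compounds 9 and 4 and comes back at compound 11. It reverses the order of fragment union so that the last bond formed is C11′=C12′. Ylide 10 (from 9, NaOMe) is condensed with excess 4 to give (6R)-12′-apo-ε-caroten-12′-al F5. This neutral C25 aldehyde can be chromatographed and crystallised free of isomeric end-group impurities, and its ee can be measured. F5 is then olefinated with ψ-ylide 5 (from 3) under base-free conditions (1,2-epoxybutane, reflux) to protect the vinylogously activated C6–H, followed by thermal Z→E isomerisation to 11.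

Step 3 is the third risk. Mono-olefination of a symmetrical dialdehyde is statistical, and the C25 aldehyde can react a second time to give lycopene. The fallback sets out from compound 4 and comes back at compound 6. It differentiates the two formyl groups before the coupling. Compound 4 is treated with neopentyl glycol (1 equiv, cat. TsOH, toluene) to give the mono-acetal (2E,4E,6E)-7-(5,5-dimethyl-1,3-dioxan-2-yl)-2-methylocta-2,4,6-trienal F6, with unreacted 4 and bis-acetal recycled. Wittig reaction of F6 with ylide 5 gives the apo-12′-lycopenal neopentyl glycol acetal F7. Dilute aq. H2SO4 in THF at rt releases 6.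

**Further compounds**
F1 | step 4 | (±)-α-ionone, (3E)-4-(2,6,6-trimethylcyclohex-2-en-1-yl)but-3-en-2-one (racemic) | CC(=O)/C=C/C1C(C)=CCCC1(C)C
F2 | step 4 | (R)-α-ionone | CC(=O)/C=C/[C@H]1C(C)=CCCC1(C)C
F3 | step 4 | (R)-vinyl-α-ionol, (1E)-3-methyl-1-[(1R)-2,6,6-trimethylcyclohex-2-en-1-yl]penta-1,4-dien-3-ol (carbinol epimers) | C=CC(C)(O)/C=C/[C@H]1C(C)=CCCC1(C)C
F4 | step 4 | (R)-ε-C15 phosphonium bromide, {(2E,4E)-3-methyl-5-[(1R)-2,6,6-trimethylcyclohex-2-en-1-yl]penta-2,4-dien-1-yl}triphenylphosphonium bromide | c1ccccc1[P+](c1ccccc1)(c1ccccc1)C/C=C(C)/C=C/[C@H]1C(C)=CCCC1(C)C.[Br-]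
F5 | step 5 | (6R)-12′-apo-ε-caroten-12′-al, all-E | O=C/C(C)=C/C=C/C=C(C)/C=C/C=C(C)/C=C/[C@H]1C(C)=CCCC1(C)C
F6 | step 3 | C10-dialdehyde mono(neopentyl glycol) acetal, (2E,4E,6E)-7-(5,5-dimethyl-1,3-dioxan-2-yl)-2-methylocta-2,4,6-trienal | O=C/C(C)=C/C=C/C=C(C)/C1OCC(C)(C)CO1
F7 | step 3 | apo-12′-lycopenal neopentyl glycol acetal (5,5-dimethyl-1,3-dioxane of 6), all-E | CC(C)=CCC/C(C)=C/C=C/C(C)=C/C=C/C(C)=C/C=C/C=C(C)/C1OCC(C)(C)CO1
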